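**Retrosynthetic overview**

1. The target comes from the free triol by peracetylation and selective loss of the phenolic acetate. The triol comes from a trans-2-aryl-2,3-dihydrobenzofuran-3-carboxylate (propanoate arm, aryl pivalate) by one global hydride reduction.
2. Key disconnection: the C3–C3a bond of the dihydrofuran ring (O1–C2–C3–C3a–C7a). The exocyclic CH2OAc carbon on C3 sits next to aryl carbon C3a, so it is read as the former C4 carbonyl carbon of a six-membered chroman-4-one. Oxidative ring contraction of an (S)-flavanone (1,2-shift of C4a from C4 to C3) forms C3–C3a, shrinks the pyranone to the furan ring and sets C3 trans to C2.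
3. The flavanone has a single stereocentre (C2). It is cut at C2–aryl into a flat chromone and an arylboronic acid, joined by an enantioselective Pd-catalysed conjugate addition.
4. The chromone comes from methyl dihydroferulate, which already holds the C3 side chain, the OMe and the phenol oxygen (ortho-iodination, acetyl coupling, enaminone cyclisation).
5. Ring order: pyranone ring (step 3), then contraction to the dihydrofuran ring (step 6). No other ring is built.

Key step: step 6

Assumption: the facial sense of the Pd/t-BuPyOx conjugate addition on the chromone is taken to parallel that on carbocyclic enones, which calls for the (R)-ligand to reach the (2S)-flavanone. If the sense proves opposite, the (S)-ligand is used and nothing else changes.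

**Route**

Step 1
Reactants: 1 methyl 3-(4-hydroxy-3-methoxyphenyl)propanoate
Product: 2 methyl 3-(4-hydroxy-3-iodo-5-methoxyphenyl)propanoate
Conditions: NIS (1.05 equiv), p-TsOH·H2O (10 mol%), MeCN, 0 °C to rt
Reagents that add atoms: N-iodosuccinimide, O=C1CCC(=O)N1I
Why: Electrophilic aromatic iodination in which the free phenol OH is the dominant director and its only open ortho/para position is the one iodinated (para holds the side chain, the other ortho the OMe), as in the iodination of vanillin.

Step 2
Reactants: 2 methyl 3-(4-hydroxy-3-iodo-5-methoxyphenyl)propanoate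
Product: 4 methyl 3-(3-acetyl-4-hydroxy-5-methoxyphenyl)propanoate, via aryl enol ether 3 (not isolated)
Conditions: Bu3Sn–C(OEt)=CH2 (1.3 equiv), PdCl2(PPh3)2 (5 mol%), toluene, 100 °C; then 2 M aq. HCl, THF, rt
Reagents that add atoms: tributyl(1-ethoxyvinyl)stannane, CCCC[Sn](CCCC)(CCCC)C(=C)OCC; water, O
Why: Stille coupling with the 1-ethoxyvinyl stannane (an acetyl anion equivalent) and acid hydrolysis of the enol ether put the acetyl group exactly where the iodine sat, which avoids the regiochemical ambiguity of a Fries rearrangement on a guaiacol ring.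

Step 3
Reactants: 4 methyl 3-(3-acetyl-4-hydroxy-5-methoxyphenyl)propanoate
Product: 6 methyl 3-(8-methoxy-4-oxo-4H-chromen-6-yl)propanoate, via enaminone 5 (not isolated)
Conditions: Me2NCH(OMe)2 (3 equiv), toluene, 100 °C; evaporate; conc. HCl, CH2Cl2, 40 °C
Reagents that add atoms: N,N-dimethylformamide dimethyl acetal, COC(OC)N(C)C
Why: Condensation of the methyl ketone with DMF-DMA gives the enaminone, and acid then drives 6-endo oxa-Michael addition of the phenol with loss of dimethylamine, the standard enaminone route to 2,3-unsubstituted chromones.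

Step 4
Reactants: 7 (4-hydroxy-3-methoxyphenyl)boronic acid
Product: 8 [4-(2,2-dimethylpropanoyloxy)-3-methoxyphenyl]boronic acid
Conditions: PivCl (1.1 equiv), pyridine (1.5 equiv), DMAP (5 mol%), CH2Cl2, 0 °C to rt; dilute aq. HCl wash
Reagents that add atoms: pivaloyl chloride, CC(C)(C)C(Cl)=O
Why: DMAP-catalysed O-acylation of the phenol (any boron-bound acyl group is hydrolysed in the aqueous work-up); the pivalate survives the acid of step 6, makes the B ring electron-poor for that step and is removed by the hydride of step 7.

Step 5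
Reactants: 6 methyl 3-(8-methoxy-4-oxo-4H-chromen-6-yl)propanoate; 8 [4-(2,2-dimethylpropanoyloxy)-3-methoxyphenyl]boronic acid (2 equiv)
Product: 9 methyl 3-[(2S)-2-[4-(2,2-dimethylpropanoyloxy)-3-methoxyphenyl]-8-methoxy-4-oxo-3,4-dihydro-2H-chromen-6-yl]propanoate
Conditions: Pd(OCOCF3)2 (5 mol%), (R)-t-BuPyOx (6 mol%), NH4PF6 (30 mol%), H2O (5 equiv), ClCH2CH2Cl, 60 °C
Reagents that add atoms: none
Why: Pd(II)/pyridine-oxazoline catalysed enantioselective conjugate addition of an arylboronic acid to a chromone (transmetalation, enantio-determining carbopalladation of C2=C3 on the face left open by the tert-butyl group of the ligand, protonolysis of the Pd enolate) sets C2 as S under neutral conditions that do not open the flavanone by retro-oxa-Michael reaction.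

Step 6
Reactants: 9 methyl 3-[(2S)-2-[4-(2,2-dimethylpropanoyloxy)-3-methoxyphenyl]-8-methoxy-4-oxo-3,4-dihydro-2H-chromen-6-yl]propanoate
Product: 12 methyl (2S,3S)-2-[4-(2,2-dimethylpropanoyloxy)-3-methoxyphenyl]-7-methoxy-5-(3-methoxy-3-oxopropyl)-2,3-dihydro-1-benzofuran-3-carboxylate, via enol ether 10 (not isolated), via iodane ketal 11 (not isolated)
Conditions: PhI(OAc)2 (1.2 equiv), cat. conc. H2SO4, HC(OMe)3, rt; aq. NaHCO3 work-up
Reagents that add atoms: trimethyl orthoformate, COC(OC)OC; water, O
Why: Acid and orthoformate convert the C4 ketone into enol ether 10, which the electrophilic iodine(III) attacks at C3 anti to the pseudo-equatorial C2 aryl group, and methanol capture gives the trans α-iodanyl ketal 11; PhI then leaves as the A-ring carbon C4a shifts from C4 to C3, and the resulting dialkoxycarbenium ion ends as the methyl ester after work-up. This is the known hypervalent-iodine (or thallium(III)) oxidative ring contraction of flavanones to methyl trans-2-aryl-2,3-dihydrobenzofuran-3-carboxylates, a semipinacol-type oxidative 1,2-aryl shift. The furan ring (O1, C2, C3, C3a, C7a) is not closed by a cyclisation but arises by contraction: C3–C3a forms through a phenonium-bridged 1,2-shift while C4 leaves the ring and becomes the exocyclic ester carbon. C3 is the only new stereocentre; it is inverted in the anti-periplanar shift of the trans-diequatorial iodane, which places the ester trans to the C2 aryl group (also the thermodynamically preferred arrangement), while C2 is not touched and stays S. The step needs migration of the A-ring carbon and not of the C2 aryl group (which would lead to an isoflavone), and no oxidation of the arenes. This is secured because the equatorial C3–I bond is anti-periplanar to the ring bond C4–C4a, the migrating carbon is activated by the ortho ring oxygen, and the pivaloyloxy group makes the B ring electron-poor, which slows both its migration and acid ionisation of the benzylic C2–O1 bond.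

Step 7
Reactants: 12 methyl (2S,3S)-2-[4-(2,2-dimethylpropanoyloxy)-3-methoxyphenyl]-7-methoxy-5-(3-methoxy-3-oxopropyl)-2,3-dihydro-1-benzofuran-3-carboxylate
Product: 13 3-[(2S,3R)-2-(4-hydroxy-3-methoxyphenyl)-3-(hydroxymethyl)-7-methoxy-2,3-dihydro-1-benzofuran-5-yl]propan-1-ol
Conditions: LiAlH4 (4 equiv), THF, 0 °C; aq. potassium sodium tartrate work-up
Reagents that add atoms: none
Why: Ester reduction with LiAlH4 turns both methyl esters into the two CH2OH arms and cleaves the aryl pivalate to the phenol in the same operation; no stereocentre is touched because hydride addition outruns enolisation at C3, and the cold, short reaction keeps the aluminium phenoxide from opening the C2–O1 bond.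

Step 8
Reactants: 13 3-[(2S,3R)-2-(4-hydroxy-3-methoxyphenyl)-3-(hydroxymethyl)-7-methoxy-2,3-dihydro-1-benzofuran-5-yl]propan-1-ol
Product: 15 3-[(2S,3R)-3-(acetoxymethyl)-2-(4-hydroxy-3-methoxyphenyl)-7-methoxy-2,3-dihydro-1-benzofuran-5-yl]propyl acetate, via triacetate 14 (not isolated)
Conditions: Ac2O (3.5 equiv), pyridine, rt; then pyrrolidine (10 equiv), 0 °C to rt, short reaction time
Reagents that add atoms: acetic anhydride, CC(=O)OC(C)=O
Why: Exhaustive O-acetylation followed by chemoselective aminolysis, in which an aryl acetate is a far better acyl donor towards a secondary amine than a primary alkyl acetate, so pyrrolidine removes only the phenolic acetate and leaves both aliphatic acetates and both stereocentres untouched.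

**Compound list**

1 | methyl 3-(4-hydroxy-3-methoxyphenyl)propanoate (methyl dihydroferulate) | COC(=O)CCc1ccc(O)c(OC)c1 | starting material
2 | methyl 3-(4-hydroxy-3-iodo-5-methoxyphenyl)propanoate | COC(=O)CCc1cc(I)c(O)c(OC)c1 | intermediate
3 | methyl 3-[3-(1-ethoxyethenyl)-4-hydroxy-5-methoxyphenyl]propanoate | COC(=O)CCc1cc(OC)c(O)c(C(=C)OCC)c1 | intermediate (not isolated)
4 | methyl 3-(3-acetyl-4-hydroxy-5-methoxyphenyl)propanoate | COC(=O)CCc1cc(OC)c(O)c(C(C)=O)c1 | intermediate
5 | methyl 3-{3-[(2E)-3-(dimethylamino)prop-2-enoyl]-4-hydroxy-5-methoxyphenyl}propanoate | COC(=O)CCc1cc(OC)c(O)c(C(=O)/C=C/N(C)C)c1 | intermediate (not isolated)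
6 | methyl 3-(8-methoxy-4-oxo-4H-chromen-6-yl)propanoate | COC(=O)CCc1cc(OC)c2OC=CC(=O)c2c1 | intermediate
7 | (4-hydroxy-3-methoxyphenyl)boronic acid | COc1cc(B(O)O)ccc1O | starting material
8 | [4-(2,2-dimethylpropanoyloxy)-3-methoxyphenyl]boronic acid | COc1cc(B(O)O)ccc1OC(=O)C(C)(C)C | intermediate
9 | methyl 3-[(2S)-2-[4-(2,2-dimethylpropanoyloxy)-3-methoxyphenyl]-8-methoxy-4-oxo-3,4-dihydro-2H-chromen-6-yl]propanoate | COC(=O)CCc1cc(OC)c2c(c1)C(=O)C[C@@H](c1ccc(OC(=O)C(C)(C)C)c(OC)c1)O2 | intermediate
10 | methyl 3-[(2S)-2-[4-(2,2-dimethylpropanoyloxy)-3-methoxyphenyl]-4,8-dimethoxy-2H-chromen-6-yl]propanoate | COC(=O)CCc1cc(OC)c2c(c1)C(OC)=C[C@@H](c1ccc(OC(=O)C(C)(C)C)c(OC)c1)O2 | intermediate (not isolated)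
11 | methyl 3-[(2R,3R)-3-[acetoxy(phenyl)-λ3-iodanyl]-2-[4-(2,2-dimethylpropanoyloxy)-3-methoxyphenyl]-4,4,8-trimethoxy-3,4-dihydro-2H-chromen-6-yl]propanoate (iodine trans to the C2 aryl group; C2 arranged as in 9, descriptor changed by CIP priority only) | COC(=O)CCc1cc(OC)c2c(c1)C(OC)(OC)[C@H](I(OC(C)=O)c1ccccc1)[C@@H](c1ccc(OC(=O)C(C)(C)C)c(OC)c1)O2 | intermediate (not isolated)
12 | methyl (2S,3S)-2-[4-(2,2-dimethylpropanoyloxy)-3-methoxyphenyl]-7-methoxy-5-(3-methoxy-3-oxopropyl)-2,3-dihydro-1-benzofuran-3-carboxylate (2,3-trans) | COc1cc([C@H]2Oc3c(OC)cc(CCC(=O)OC)cc3[C@@H]2C(=O)OC)ccc1OC(=O)C(C)(C)C | intermediate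
13 | 3-[(2S,3R)-2-(4-hydroxy-3-methoxyphenyl)-3-(hydroxymethyl)-7-methoxy-2,3-dihydro-1-benzofuran-5-yl]propan-1-ol (2,3-trans) | COc1cc([C@H]2Oc3c(OC)cc(CCCO)cc3[C@@H]2CO)ccc1O | intermediate
14 | 3-[(2S,3R)-2-(4-acetoxy-3-methoxyphenyl)-3-(acetoxymethyl)-7-methoxy-2,3-dihydro-1-benzofuran-5-yl]propyl acetate | COc1cc([C@H]2Oc3c(OC)cc(CCCOC(C)=O)cc3[C@@H]2COC(C)=O)ccc1OC(C)=O | intermediate (not isolated)
15 | 3-[(2S,3R)-3-(acetoxymethyl)-2-(4-hydroxy-3-methoxyphenyl)-7-methoxy-2,3-dihydro-1-benzofuran-5-yl]propyl acetate (2,3-trans) | COc1cc([C@H]2Oc3c(OC)cc(CCCOC(C)=O)cc3[C@@H]2COC(C)=O)ccc1O | target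

**Summary**

Total step count: 8. Longest linear sequence: 7 (steps 1, 2, 3, 5, 6, 7, 8); step 4 is a one-step side branch.

Steps most likely to fail:

Step 6 (ring contraction). What may go wrong: migration of the C2 aryl group in place of the A-ring carbon (isoflavone pathway), dehydrogenation to the flavone, or acid ionisation at C2 with erosion of enantiopurity. The fallback sets out from 9 and comes back at 12, and replaces the iodine(III) shift by a Wolff ring contraction. The ketone 9 is C-trifluoroacetylated at C3 (LiHMDS, THF, −78 °C, then CF3CO2CH2CF3) to give the 3-trifluoroacetyl flavanone F1, held in its enol form. Detrifluoroacetylative diazo transfer (MsN3, Et3N, MeCN, rt) then gives the 3-diazoflavanone F2. Irradiation (about 350 nm) in MeOH expels nitrogen, C4a migrates to the carbene carbon C3, and methanol traps the ring-contracted ketene. This should give 12 together with its C3 epimer, the cis ester F3. Treatment of the mixture with DBU in toluene at rt should funnel F3 into the trans ester 12, since only C3 is epimerisable.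

Step 5 (enantioselective conjugate addition). What may go wrong: insufficient facial discrimination on the 8-methoxy chromone, the opposite sense of induction, or slow carbopalladation. The fallback sets out from 6 and 8 and comes back at 9, and replaces asymmetric catalysis by a kinetic resolution. Conjugate addition with the achiral Pd(OCOCF3)2/2,2'-bipyridine catalyst gives the racemic flavanone F4. Ru–TsDPEN asymmetric transfer hydrogenation (RuCl(p-cymene)(TsDPEN), HCO2H/Et3N, rt, stopped slightly past half conversion) then reduces one enantiomer, with the catalyst antipode chosen so that the (2R)-ketone reacts. The unwanted enantiomer becomes the cis-flavan-4-ol F5, and (S)-9 is recovered by chromatography.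

Step 8 (acetylation and selective phenolic deacetylation). What may go wrong: loss of chemoselectivity in the aminolysis (partial cleavage of an aliphatic acetate or incomplete cleavage of the aryl acetate). The fallback sets out from 13 and comes back at 15, and replaces "acetylate all, remove one" by a direct chemoselective acylation. Immobilised Candida antarctica lipase B with vinyl acetate in MTBE at 40 °C should acetylate the two primary aliphatic alcohols and leave the phenol free. No new compound arises on this path (F0).

**Further compounds**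

F1 | step 6 | methyl 3-[(2R)-2-[4-(2,2-dimethylpropanoyloxy)-3-methoxyphenyl]-4-hydroxy-8-methoxy-3-(trifluoroacetyl)-2H-chromen-6-yl]propanoate (enol form; C2 arranged as in 9) | COC(=O)CCc1cc(OC)c2c(c1)C(O)=C(C(=O)C(F)(F)F)[C@@H](c1ccc(OC(=O)C(C)(C)C)c(OC)c1)O2
F2 | step 6 | methyl 3-[(2R)-3-diazo-2-[4-(2,2-dimethylpropanoyloxy)-3-methoxyphenyl]-8-methoxy-4-oxo-3,4-dihydro-2H-chromen-6-yl]propanoate (C2 arranged as in 9) | COC(=O)CCc1cc(OC)c2c(c1)C(=O)C(=[N+]=[N-])[C@@H](c1ccc(OC(=O)C(C)(C)C)c(OC)c1)O2
F3 | step 6 | methyl (2S,3R)-2-[4-(2,2-dimethylpropanoyloxy)-3-methoxyphenyl]-7-methoxy-5-(3-methoxy-3-oxopropyl)-2,3-dihydro-1-benzofuran-3-carboxylate (2,3-cis) | COc1cc([C@H]2Oc3c(OC)cc(CCC(=O)OC)cc3[C@H]2C(=O)OC)ccc1OC(=O)C(C)(C)C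
F4 | step 5 | methyl 3-[(2RS)-2-[4-(2,2-dimethylpropanoyloxy)-3-methoxyphenyl]-8-methoxy-4-oxo-3,4-dihydro-2H-chromen-6-yl]propanoate (racemate) | COC(=O)CCc1cc(OC)c2c(c1)C(=O)CC(c1ccc(OC(=O)C(C)(C)C)c(OC)c1)O2
F5 | step 5 | methyl 3-[(2R,4R)-2-[4-(2,2-dimethylpropanoyloxy)-3-methoxyphenyl]-4-hydroxy-8-methoxy-3,4-dihydro-2H-chromen-6-yl]propanoate (2,4-cis) | COC(=O)CCc1cc(OC)c2c(c1)[C@H](O)C[C@H](c1ccc(OC(=O)C(C)(C)C)c(OC)c1)O2
F0 | step 8 | none | none
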